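**Retrosynthetic overview**
1. Prinsepiol 11 is a C2-symmetric, cis-fused 3,7-dioxabicyclo[3.3.0]octane (ring A: C1, C2, O3, C4, C5; ring B: C5, C6, O7, C8, C1). The enabling feature: each benzylic carbon (C2, C6) bears a ring oxygen (O3, O7), lies para to the free 4-OH of its guaiacyl ring, and adjoins a bridgehead carbinol (C1, C5). Each half is therefore the alcohol adduct of a p-quinone methide, and its neighbouring OH can be the oxygen of a former C1–C2 (C5–C6) oxirane.
2. C2–O3 and C6–O7 are disconnected together: 11 ⇒ bis(p-quinone methide) tetraol 10 ⇒ bisphenol bis-epoxide 9 ⇒ its diacetate 8. Both rings form in the last step, ring A first and ring B across it, copying the bis(quinone methide) closure that builds furofuran lignans in nature.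
3. 8 ⇒ achiral, flat (E,E)-diene-diol 7, which already holds all twenty skeletal carbons. One two-fold Sharpless epoxidation sets the absolute configuration.
4. 7 ⇒ central C–C bond by nickel homocoupling of the (Z)-α-bromocinnamate 4 ⇒ vanillin acetate 1 + ylide 2.

Key step: step 6

Assumption: the geometry of the exocyclic C=C bonds of transient 10 is lost again on ring closure, so it is left open in its SMILES.

**Step 1**
Reactants: 1 vanillin acetate; 2 ethyl (triphenylphosphoranylidene)acetate
Product: 4 ethyl (Z)-3-(4-acetoxy-3-methoxyphenyl)-2-bromoprop-2-enoate, via bromo ylide 3 (not isolated)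
Conditions: 2, NBS (1.05 equiv), CH2Cl2, −20 °C; then 1, −20 °C → rt
Reagents that add atoms: N-bromosuccinimide, O=C1CCC(=O)N1Br
Why: NBS brominates the stabilised ylide at carbon and the succinimide anion removes the proton to give 3, which undergoes a Wittig olefination of the aromatic aldehyde under the usual stabilised-ylide control (aryl trans to CO2Et, hence the Z-bromoalkene), and the neutral medium leaves the aryl acetate alone.

**Step 2**
Reactants: 4 ethyl (Z)-3-(4-acetoxy-3-methoxyphenyl)-2-bromoprop-2-enoate (two molecules)
Product: 5 diethyl (2E,3E)-2,3-bis[(4-acetoxy-3-methoxyphenyl)methylidene]butanedioate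
Conditions: NiCl2(PPh3)2 (15 mol %), Zn dust, Et4NI, THF, 50 °C
Reagents that add atoms: none
Why: Nickel-catalysed reductive homocoupling of an alkenyl bromide (Ullmann type, zerovalent nickel regenerated by Zn) joins the two bromine-bearing sp2 carbons with retention, so aryl stays cis to the new C–C bond; the E,E-bis(arylidene)succinate should also be the most stable isomer, so geometric leakage at nickel should drain to the same product, and esters and aryl acetates are inert to the PPh3-ligated catalyst at this temperature.

**Step 3**
Reactants: 5 diethyl (2E,3E)-2,3-bis[(4-acetoxy-3-methoxyphenyl)methylidene]butanedioate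
Product: 6 (2E,3E)-2,3-bis[(4-hydroxy-3-methoxyphenyl)methylidene]butane-1,4-diol
Conditions: i-Bu2AlH (DIBAL-H, 10 equiv), CH2Cl2/toluene, −78 → 0 °C; aq. potassium sodium tartrate
Reagents that add atoms: none
Why: DIBAL-H 1,2-reduction of α,β-unsaturated esters to allylic alcohols (the standard ferulate-to-coniferyl-alcohol reduction) leaves the trisubstituted alkenes and their geometry untouched, and the reductive loss of the two aryl acetates in the same flask is intended because no acyl group survives this step.

**Step 4**
Reactants: 6 (2E,3E)-2,3-bis[(4-hydroxy-3-methoxyphenyl)methylidene]butane-1,4-diol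
Product: 7 (2E,3E)-2,3-bis[(4-acetoxy-3-methoxyphenyl)methylidene]butane-1,4-diol
Conditions: Ac2O (2.1 equiv), aq. NaOH (2.1 equiv), THF, 0 °C
Reagents that add atoms: acetic anhydride, CC(=O)OC(C)=O
Why: In this Schotten–Baumann-type chemoselective acylation aqueous NaOH ionises only the phenols, whose phenoxides outrun the neutral primary allylic alcohols for Ac2O, and the acetate switches the para oxygen from a strong donor to a weak acceptor so that the benzylic oxiranes of step 5 can be made and handled.

**Step 5**
Reactants: 7 (2E,3E)-2,3-bis[(4-acetoxy-3-methoxyphenyl)methylidene]butane-1,4-diol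
Product: 8 [(2S,2'S,3S,3'S)-3,3'-bis(4-acetoxy-3-methoxyphenyl)-[2,2'-bioxirane]-2,2'-diyl]dimethanol
Conditions: Ti(OiPr)4 (20 mol %), L-(+)-diisopropyl tartrate (26 mol %), t-BuOOH (decane, 4 equiv), 4 Å MS, CH2Cl2, −20 °C; non-basic work-up (aq. citric acid)
Reagents that add atoms: tert-butyl hydroperoxide, CC(C)(C)OO
Why: In this two-fold Katsuki–Sharpless asymmetric epoxidation each half is a 2,3-disubstituted allylic alcohol of the (E)-α-phenylcinnamyl alcohol type (a privileged substrate class) and the twisted diene lets the halves react independently; L-(+)-tartrate directs oxygen to the face that makes all four oxirane carbons S (the quaternary C–O bonds are the later C1–OH and C5–OH bonds), syn transfer keeps aryl trans to CH2OH, and the second catalyst-controlled event diverts the minor mono-epoxide enantiomer into the separable meso isomer (Horeau amplification).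

**Step 6**
Reactants: 8 [(2S,2'S,3S,3'S)-3,3'-bis(4-acetoxy-3-methoxyphenyl)-[2,2'-bioxirane]-2,2'-diyl]dimethanol
Product: 11 prinsepiol [(1S,2R,5S,6R)-2,6-bis(4-hydroxy-3-methoxyphenyl)-3,7-dioxabicyclo[3.3.0]octane-1,5-diol], via bisphenol bis-epoxide 9 (not isolated), via bis-quinone-methide tetraol 10 (not isolated)
Conditions: K2CO3 (0.3 equiv), MeOH/THF 1:4 (0.01 M, degassed), 0 °C → rt; then aq. NH4Cl
Reagents that add atoms: none
Why: Proposed new method: catalytic methoxide transesterifies the two aryl acetates, each freed phenoxide of 9 pushes through its arene and expels the benzylic oxirane oxygen in a strain-driven 1,6-elimination to give the p-quinone methide carbinols of 10, and the CH2OH group on C5 then adds to C2 and the CH2OH group on C1 to C6 (oxa-1,6-addition with rearomatisation), so that from 9 onward the cascade is a pure isomerisation. The closest known reaction types are the 1,6-elimination of unmasked p-hydroxybenzyl esters and ethers (p-quinone methide release from 4-acetoxybenzyl derivatives, self-immolative linkers) and the double intramolecular hydroxyl capture of the bis(quinone methide) that arises in the oxidative 8-8' dimerisation of coniferyl alcohol to pinoresinol, which this step copies; new is the oxirane oxygen as leaving group, which stays behind as the bridgehead OH. Ring A (C2–O3) and then ring B (C6–O7) each close 5-exo-trig onto the exocyclic C=C of a quinone methide, which replaces the geometrically poor 5-endo-tet attack on the intact oxirane, while the 4-exo closures to oxetanes open to the geminal CH2OH and the tertiary OH groups are not competitive. C1 and C5 keep the C–O bonds and the S configuration made in step 5 and control the two new centres: in the closing conformer the carbon that carries the nucleophile stands perpendicular to the quinone methide plane and A(1,3) strain places the small OH rather than the CH2 group beside the ring, so aryl ends cis to the neighbouring bridgehead OH (exo, R at C2 and C6), the second closure being reinforced by the convex face of the cis-fused bicycle. A more concerted, invertive opening of the S-configured benzylic carbon of the E-derived oxirane leads to the same R centres, so both mechanistic extremes converge. The step needs cleavage of the benzylic and not the quaternary C–O bond (secured by the para phenoxide), ring closure faster than capture by methanol or a second phenoxide (secured by the 1,4 relation of OH and quinone methide carbon and by high dilution, the quaternary neighbour also blocking tautomerisation to a vinylphenol), and it edits the stereoisomers, since the meso bis-epoxide would have to form a trans-fused bicycle and stops after one ring.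

**Compound list**
1 | vanillin acetate (4-formyl-2-methoxyphenyl acetate) | CC(=O)Oc1ccc(C=O)cc1OC | starting material
2 | ethyl (triphenylphosphoranylidene)acetate | CCOC(=O)C=P(c1ccccc1)(c1ccccc1)c1ccccc1 | starting material
3 | ethyl bromo(triphenylphosphoranylidene)acetate | CCOC(=O)C(Br)=P(c1ccccc1)(c1ccccc1)c1ccccc1 | intermediate
4 | ethyl (Z)-3-(4-acetoxy-3-methoxyphenyl)-2-bromoprop-2-enoate | CCOC(=O)/C(Br)=C/c1ccc(OC(C)=O)c(OC)c1 | intermediate
5 | diethyl (2E,3E)-2,3-bis[(4-acetoxy-3-methoxyphenyl)methylidene]butanedioate | CCOC(=O)/C(=C/c1ccc(OC(C)=O)c(OC)c1)/C(=C\c1ccc(OC(C)=O)c(OC)c1)C(=O)OCC | intermediate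
6 | (2E,3E)-2,3-bis[(4-hydroxy-3-methoxyphenyl)methylidene]butane-1,4-diol | OC/C(=C/c1ccc(O)c(OC)c1)/C(=C\c1ccc(O)c(OC)c1)CO | intermediate
7 | (2E,3E)-2,3-bis[(4-acetoxy-3-methoxyphenyl)methylidene]butane-1,4-diol | OC/C(=C/c1ccc(OC(C)=O)c(OC)c1)/C(=C\c1ccc(OC(C)=O)c(OC)c1)CO | intermediate
8 | [(2S,2'S,3S,3'S)-3,3'-bis(4-acetoxy-3-methoxyphenyl)-[2,2'-bioxirane]-2,2'-diyl]dimethanol | CC(=O)Oc1ccc(cc1OC)[C@@H]2O[C@]2(CO)[C@@]3(CO)O[C@H]3c4ccc(OC(C)=O)c(OC)c4 | intermediate
9 | [(2S,2'S,3S,3'S)-3,3'-bis(4-hydroxy-3-methoxyphenyl)-[2,2'-bioxirane]-2,2'-diyl]dimethanol | COc1cc(ccc1O)[C@@H]2O[C@]2(CO)[C@@]3(CO)O[C@H]3c4ccc(O)c(OC)c4 | intermediate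
10 | (2R,3R)-2,3-bis(hydroxymethyl)-1,4-bis(3-methoxy-4-oxocyclohexa-2,5-dien-1-ylidene)butane-2,3-diol | COC1=CC(=C[C@@](O)(CO)[C@](O)(CO)C=C2C=CC(=O)C(OC)=C2)C=CC1=O | intermediate
11 | prinsepiol, (1S,2R,5S,6R)-2,6-bis(4-hydroxy-3-methoxyphenyl)-3,7-dioxabicyclo[3.3.0]octane-1,5-diol | COc1cc([C@H]2OC[C@]3(O)[C@@H](c4ccc(O)c(OC)c4)OC[C@]23O)ccc1O | target

**Count**
Total steps: 6. Longest linear sequence: 6 (from 1).

**Steps most likely to fail**

Step 6 (Proposed new method). Several processes could compete:
- capture of the quinone methide by methanol or by a phenoxide of a second molecule;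
- a semipinacol shift of the carbinol next to the quinone methide;
- base-induced Payne migration before the acetates are gone;
- weak facial control in the first closure.

The fallback uses known chemistry with a cationic instead of an anionic trigger. It sets out from 8 with the acetates kept. Both rings are closed by acid-catalysed intramolecular opening of the aryl oxiranes at the benzylic carbon by the γ-hydroxyl groups (camphorsulfonic acid cat. or BF3·OEt2, CH2Cl2, −40 → 0 °C), the reaction type used for 2-aryl-3-hydroxytetrahydrofurans. Opening with inversion of the E-derived oxiranes should give prinsepiol 4,4'-di-O-acetate F1. Ordinary methanolysis of F1 (K2CO3, MeOH) comes back to the route at 11.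

Step 5. Several processes could compete:
- slow or mismatched second oxygen transfer next to the first, fully substituted oxirane carbon;
- chelation of the 1,4-diol to titanium with loss of enantioface selection;
- Lewis-acid opening of the intermediate alkenyl oxirane;
- transesterification of the aryl acetates by the titanium alkoxide.

The fallback replaces alkoxide-directed oxygen transfer by a non-directed chiral dioxirane. It sets out from 7, which is submitted to a Shi epoxidation. The reagent is the L-fructose-derived enantiomer of the Shi ketone, the antipode being needed for S benzylic carbons. Conditions are KHSO5 (as Oxone), NaHCO3 buffer near pH 8 to spare the aryl acetates, MeCN/aq. Na2EDTA, 0 °C. Trisubstituted styrenes and free hydroxyalkenes are established substrates. This comes back to the route at 8 and makes no compound outside the list (F0).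

Step 2. Possible failures are hydrodebromination of the alkenylnickel species, loss of alkene geometry, or sluggish reductive elimination between two crowded α-carbons. The fallback replaces the reductive dimerisation by a stepwise cross-coupling and sets out from 4. Half of 4 is converted by Miyaura borylation (B2pin2, PdCl2(dppf), KOAc, dioxane, 80 °C) into ethyl (E)-3-(4-acetoxy-3-methoxyphenyl)-2-(4,4,5,5-tetramethyl-1,3,2-dioxaborolan-2-yl)prop-2-enoate F2. F2 is joined to the other half of 4 by Suzuki–Miyaura coupling (Pd(PPh3)4, K3PO4, dioxane, 60 °C) with retention at both partners, which comes back to the route at 5.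

**Further compounds**
F1 | step 6 | prinsepiol 4,4'-di-O-acetate | COc1cc([C@H]2OC[C@]3(O)[C@@H](c4ccc(OC(C)=O)c(OC)c4)OC[C@]23O)ccc1OC(C)=O
F0 | step 5 | none | none
F2 | step 2 | ethyl (E)-3-(4-acetoxy-3-methoxyphenyl)-2-(4,4,5,5-tetramethyl-1,3,2-dioxaborolan-2-yl)prop-2-enoate | CCOC(=O)/C(B1OC(C)(C)C(C)(C)O1)=C/c1ccc(OC(C)=O)c(OC)c1
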